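**Retrosynthetic overview**

1. The target reads as fisetinidol-(4α→6)-fisetinidol-(4α→6)-[fisetinidol-(4α→8)]-catechin, all units (2R,3S), all 3,4-trans. It comes from hydrogenolysis of a nona-O-benzyl tetramer that carries benzyl ethers only on the three fisetinidol units.
2. C4(middle fisetinidol)–C6(catechin) is cut to give a benzylated fisetinidol-(4α→6)-fisetinidol with a C4–O leaving group plus fisetinidol-(4α→8)-catechin. The free phloroglucinol ring of the latter is the only strong nucleophile, and its C8 is arylated first, from catechin itself.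
3. The C4–O leaving group of the dimer comes from a late benzylic C–H to C–O oxidation (DDQ/alcohol). The dimer comes from a flavan-3,4-diol cation plus its 4-deoxy congener (C4→C6).
4. Every fisetinidol unit comes from one (2R,3R)-dihydroflavonol whose pyran ring is closed by C–O bond formation. This is a new catalytic enantioselective epoxidation/6-endo phenol cyclisation of an achiral 2'-hydroxychalcone; it makes C3–O and O1–C2 and sets C2 and C3, and C4 follows by hydride.
5. Ring order: aromatic rings are bought; the fisetinidol pyran ring is made in one batch and used three times; then the interflavanyl bonds A–B, D–catechin and AB–catechin. The catechin rings are bought.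

Assumption: the three building blocks of steps 1 and 7 are taken as commercial, and where a C4 leaving group is ionised later only its major epimer is drawn.

Unit labels: unit A is the upper fisetinidol, unit B the middle fisetinidol, unit C the catechin, unit D the C8-bound fisetinidol.

**Route**

Step 1
Reactants: 1 4'-benzyloxy-2'-hydroxyacetophenone; 2 3,4-bis(benzyloxy)benzaldehyde
Product: 3 (E)-2'-hydroxy-4',3,4-tris(benzyloxy)chalcone
Conditions: KOH (3 equiv), EtOH–H2O, 25 °C; then aq. HCl
Reagents that add atoms: none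
Why: Claisen–Schmidt aldol condensation of the acetophenone enolate on the non-enolisable aldehyde gives the conjugated E-enone after dehydration, and the benzyl ethers are inert to base.

Step 2
Reactants: 3 (E)-2'-hydroxy-4',3,4-tris(benzyloxy)chalcone
Product: 5 tri-O-benzyl-(+)-fustin [(2R,3R)-7-(benzyloxy)-2-[3,4-bis(benzyloxy)phenyl]-3-hydroxychroman-4-one], via epoxy ketone 4 (not isolated)
Conditions: Sc(OTf)3 (5 mol%), chiral N,N'-dioxide ligand (propane-1,3-diyl-linked bis-N-oxide of pipecolic acid 2,6-diisopropylanilide, 5.5 mol%; the enantiomer that gives the (αR,βS)-epoxide, chosen by trial), 30% aq. H2O2 (1.5 equiv), THF, 0 → 25 °C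
Reagents that add atoms: hydrogen peroxide, OO
Why: Proposed new method: an enantioselective arrested Algar–Flynn–Oyamada reaction in which the 2'-hydroxy ketone binds trivalent scandium as a six-membered O,O-chelate inside the chiral N,N'-dioxide pocket, which locks the enone, raises its electrophilicity and blocks oxa-Michael closure; metal-bound hydroperoxide then adds to one face of Cβ and closes to the (αR,βS)-epoxide 4 (Weitz–Scheffer), whose scandium-activated benzylic C–O bond is opened 6-endo by the ortho-phenol with inversion, giving C2 (R) trans to the retained C3 carbinol (R); the closest known reactions are the Lewis-acid-catalysed asymmetric H2O2 epoxidation of simple chalcones and the racemic base-mediated Algar–Flynn–Oyamada cyclisation.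

Step 3
Reactants: 5 tri-O-benzyl-(+)-fustin
Product: 6 tri-O-benzyl-(+)-mollisacacidin [(2R,3S,4R)-7-(benzyloxy)-2-[3,4-bis(benzyloxy)phenyl]chromane-3,4-diol]
Conditions: NaBH4 (2 equiv), THF–MeOH, 0 °C
Reagents that add atoms: none
Why: Substrate-controlled borohydride 1,2-reduction of the chromanone, where axial hydride delivery gives the equatorial 4-OH trans to the 3-OH (2,3-trans-3,4-trans) as is usual for 2,3-trans-dihydroflavonols; C2 and C3 are untouched.

Step 4
Reactants: 6 tri-O-benzyl-(+)-mollisacacidin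
Product: 7 tri-O-benzyl-(−)-fisetinidol [(2R,3S)-7-(benzyloxy)-2-[3,4-bis(benzyloxy)phenyl]chroman-3-ol]
Conditions: Et3SiH (5 equiv), TFA (3 equiv), CH2Cl2 (0.02 M), −30 → 0 °C
Reagents that add atoms: none
Why: Ionic hydrogenation (Kursanov–Parnes) in which TFA ionises the p-benzyloxy-stabilised C4 carbinol and excess silane traps the cation faster than any arene can; no stereocentre is made.

Step 5
Reactants: 6 tri-O-benzyl-(+)-mollisacacidin; 7 tri-O-benzyl-(−)-fisetinidol (3 equiv, excess recovered)
Product: 8 tri-O-benzylfisetinidol-(4α→6)-tri-O-benzylfisetinidol (both units 2R,3S; unit A 3,4-trans; unit B has C4H2)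
Conditions: TMSOTf (0.1 equiv), 4 Å MS, CH2Cl2, −60 → −20 °C, 6 added over 2 h
Reagents that add atoms: none
Why: Friedel–Crafts arylation of the flavan-4-yl cation, which attacks the most accessible activated position of 7 (C6, para to O1 and ortho to the 7-benzyloxy group) from the face anti to the 3-OH to set the 4α bond, while slow addition into excess 7 suppresses self-condensation of 6.

Step 6
Reactants: 8 tri-O-benzylfisetinidol-(4α→6)-tri-O-benzylfisetinidol
Product: 9 tri-O-benzylfisetinidol-(4α→6)-4β-(2-ethoxyethoxy)-tri-O-benzylfisetinidol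
Conditions: DDQ (2 equiv), 2-ethoxyethanol (10 equiv), CH2Cl2, 25 °C
Reagents that add atoms: 2-ethoxyethanol, CCOCCO
Why: DDQ benzylic C–H oxidation (oxidative etherification) removes hydride from the only benzylic CH2, C4 of unit B, to a p-benzyloxy-stabilised cation that the alcohol traps anti to the C2 aryl group, whereas the congested C4 methine of unit A lies in the plane of its flanking aryl ring and is not abstracted; the new C4 configuration is lost again in step 8.

Step 7
Reactants: 6 tri-O-benzyl-(+)-mollisacacidin; 10 (+)-catechin (4 equiv, excess recovered)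
Product: 11 tri-O-benzylfisetinidol-(4α→8)-catechin
Conditions: BF3·OEt2 (0.3 equiv), THF–CH2Cl2 1:1, −20 → 0 °C
Reagents that add atoms: none
Why: Friedel–Crafts arylation in which the free phloroglucinol-type ring of catechin is far more nucleophilic than any benzylated ring, reacts mainly at C8 (about 3:1 over C6 in the free-phenol series) and is attacked anti to the 3-OH of the cation to give the 4α bond; excess catechin prevents double arylation.

Step 8
Reactants: 9 tri-O-benzylfisetinidol-(4α→6)-4β-(2-ethoxyethoxy)-tri-O-benzylfisetinidol; 11 tri-O-benzylfisetinidol-(4α→8)-catechin (1.5 equiv)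
Product: 12 nona-O-benzyl tetramer [tri-O-benzylfisetinidol-(4α→6)-tri-O-benzylfisetinidol-(4α→6)-[tri-O-benzylfisetinidol-(4α→8)]-catechin]
Conditions: BF3·OEt2 (0.3 equiv), 4 Å MS, THF–CH2Cl2 1:1, −20 → 0 °C
Reagents that add atoms: none
Why: Friedel–Crafts arylation in which BF3 ionises the 4-alkoxy group of unit B and the cation is taken up by the only free-phenolic, triply activated carbon left in 11 (C6 of the catechin unit), anti to the 3-OH of unit B, which sets the second 4α→6 bond.

Step 9
Reactants: 12 nona-O-benzyl tetramer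
Product: 13 fisetinidol-(4α→6)-fisetinidol-(4α→6)-[fisetinidol-(4α→8)]-catechin (CNP0263622.1)
Conditions: H2 (1 atm), Pd(OH)2/C (20 wt%), THF–MeOH 1:1, 25 °C
Reagents that add atoms: none
Why: Catalytic hydrogenolysis cleaves the nine aryl benzyl ethers while the interflavanyl C–C bonds of the 5-deoxy units and all eleven stereocentres stay untouched.

**Compound list**

1 | 4'-benzyloxy-2'-hydroxyacetophenone | CC(=O)c1ccc(OCc2ccccc2)cc1O | starting material
2 | 3,4-bis(benzyloxy)benzaldehyde | O=Cc1ccc(OCc2ccccc2)c(OCc2ccccc2)c1 | starting material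
3 | (E)-1-[4-(benzyloxy)-2-hydroxyphenyl]-3-[3,4-bis(benzyloxy)phenyl]prop-2-en-1-one | O=C(/C=C/c1ccc(OCc2ccccc2)c(OCc2ccccc2)c1)c1ccc(OCc2ccccc2)cc1O | intermediate
4 | [4-(benzyloxy)-2-hydroxyphenyl][(2R,3S)-3-[3,4-bis(benzyloxy)phenyl]oxiran-2-yl]methanone | O=C([C@@H]1O[C@H]1c1ccc(OCc2ccccc2)c(OCc2ccccc2)c1)c1ccc(OCc2ccccc2)cc1O | intermediate
5 | (2R,3R)-7-(benzyloxy)-2-[3,4-bis(benzyloxy)phenyl]-3-hydroxychroman-4-one (tri-O-benzyl-(+)-fustin) | c1ccccc1COc1ccc2c(c1)O[C@H](c1ccc(OCc3ccccc3)c(OCc3ccccc3)c1)[C@@H](O)C2=O | intermediate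
6 | (2R,3S,4R)-7-(benzyloxy)-2-[3,4-bis(benzyloxy)phenyl]chromane-3,4-diol (tri-O-benzyl-(+)-mollisacacidin) | c1ccccc1COc1ccc2c(c1)O[C@H](c1ccc(OCc3ccccc3)c(OCc3ccccc3)c1)[C@@H](O)[C@@H]2O | intermediate
7 | (2R,3S)-7-(benzyloxy)-2-[3,4-bis(benzyloxy)phenyl]chroman-3-ol (tri-O-benzyl-(−)-fisetinidol) | c1ccccc1COc1ccc2c(c1)O[C@H](c1ccc(OCc3ccccc3)c(OCc3ccccc3)c1)[C@@H](O)C2 | intermediate
8 | tri-O-benzylfisetinidol-(4α→6)-tri-O-benzylfisetinidol | c1ccccc1COc1ccc2c(c1)O[C@H](c1ccc(OCc3ccccc3)c(OCc3ccccc3)c1)[C@@H](O)[C@@H]2c1cc2c(cc1OCc1ccccc1)O[C@H](c1ccc(OCc3ccccc3)c(OCc3ccccc3)c1)[C@@H](O)C2 | intermediate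
9 | tri-O-benzylfisetinidol-(4α→6)-4β-(2-ethoxyethoxy)-tri-O-benzylfisetinidol | c1ccccc1COc1ccc2c(c1)O[C@H](c1ccc(OCc3ccccc3)c(OCc3ccccc3)c1)[C@@H](O)[C@@H]2c1cc2c(cc1OCc1ccccc1)O[C@H](c1ccc(OCc3ccccc3)c(OCc3ccccc3)c1)[C@@H](O)[C@H]2OCCOCC | intermediate
10 | (+)-catechin, (2R,3S) | O[C@H]1Cc2c(O)cc(O)cc2O[C@@H]1c1ccc(O)c(O)c1 | starting material
11 | tri-O-benzylfisetinidol-(4α→8)-catechin | c1c(O)c2c(c([C@@H]3c4ccc(OCc5ccccc5)cc4O[C@H](c4ccc(OCc5ccccc5)c(OCc5ccccc5)c4)[C@H]3O)c1O)O[C@H](c1ccc(O)c(O)c1)[C@@H](O)C2 | intermediate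
12 | tri-O-benzylfisetinidol-(4α→6)-tri-O-benzylfisetinidol-(4α→6)-[tri-O-benzylfisetinidol-(4α→8)]-catechin | c1ccccc1COc1ccc2c(c1)O[C@H](c1ccc(OCc3ccccc3)c(OCc3ccccc3)c1)[C@@H](O)[C@@H]2c1cc2c(cc1OCc1ccccc1)O[C@H](c1ccc(OCc3ccccc3)c(OCc3ccccc3)c1)[C@@H](O)[C@@H]2c1c(O)c2c(c([C@@H]3c4ccc(OCc5ccccc5)cc4O[C@H](c4ccc(OCc5ccccc5)c(OCc5ccccc5)c4)[C@H]3O)c1O)O[C@H](c1ccc(O)c(O)c1)[C@@H](O)C2 | intermediate
13 | fisetinidol-(4α→6)-fisetinidol-(4α→6)-[fisetinidol-(4α→8)]-catechin | Oc1ccc2c(c1)O[C@H](c1ccc(O)c(O)c1)[C@@H](O)[C@@H]2c1cc2c(cc1O)O[C@H](c1ccc(O)c(O)c1)[C@@H](O)[C@@H]2c1c(O)c2c(c([C@@H]3c4ccc(O)cc4O[C@H](c4ccc(O)c(O)c4)[C@H]3O)c1O)O[C@H](c1ccc(O)c(O)c1)[C@@H](O)C2 | target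

**Step count and risk**

Total steps: 9. Longest linear sequence: 8 (steps 1, 2, 3, 4, 5, 6, 8, 9). Step 7 is the side branch, and compound 6 is made once and used three times.

Steps most likely to fail:

Step 2 (the proposed new step). The scandium chelate may turn over slowly, the ee may be insufficient, or the Lewis acid may divert the electron-rich epoxide into aroyl migration.

Step 6. DDQ may attack the doubly benzylic C4–H of unit A or over-oxidise, and the 5-deoxy ring is harder to oxidise than a phloroglucinol ring. The fallback avoids C–H oxidation; it sets out from 6 and comes back at 12. Compound 6 is self-condensed under acid (TMSOTf 0.05 equiv, CH2Cl2, −40 °C, stopped near 30% conversion, unreacted 6 recycled). This gives the dimeric flavan-3,4-diol F1, which already carries the C4 oxygen on unit B. F1 is coupled directly with 11 under the conditions of step 8, with the C4 hydroxyl as the leaving group, to give 12.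

Step 8. C6 of the catechin unit is flanked by two hydroxyls, the cation is a bulky dimer, and the 4β epimer or acid-promoted ether scrambling may compete.

**Further compounds**

F1 | step 6 | tri-O-benzylfisetinidol-(4α→6)-tri-O-benzylmollisacacidin (dimeric 3,4-diol, 4α-OH on unit B) | c1ccccc1COc1ccc2c(c1)O[C@H](c1ccc(OCc3ccccc3)c(OCc3ccccc3)c1)[C@@H](O)[C@@H]2c1cc2c(cc1OCc1ccccc1)O[C@H](c1ccc(OCc3ccccc3)c(OCc3ccccc3)c1)[C@@H](O)[C@@H]2O
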